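**Plan**
- The target is achiral. Benzoate ring A carries, in order around the ring, the methyl ester, a methyl group, a hydrogen, a hydroxyl, a hydroxymethyl group and the diaryl ether oxygen. That oxygen joins it to phthalide ring B (B3a on the lactone CH2, B4 CH3, B5 ether O, B6 and B7 OH, B7a on the lactone C=O).
- The retrosynthesis cuts B3a–B4, B7–B7a and the lactone O–C(=O) bond. The contiguous oxygens on B5, B6 and B7, with B7 next to the carbonyl-bearing B7a, are the imprint of a 1,1,2,3-tetraoxygenated penta-1,3-diene (a vinylketene acetal). B3a, B7a and the two lactone carbons are a 4-silyloxybut-2-ynoate.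
- The diene goes back to a 3-aryloxy-2-oxopentanoate. This is cut at the bond between the ring A ether oxygen and its sp3 carbon, giving the ring A phenol and methyl 3-bromo-2-oxopentanoate. Ring A comes from methyl orsellinate by formylation between its two hydroxyls.
- Forward: ring A is completed and masked as an acetonide, the five-carbon chain is joined by O-alkylation, and two silylations give the diene. The arene of ring B and the lactone then form in one operation, and acid frees the last two hydroxyls.
- No stereocentre is present in the target. The racemic centre of the keto ester and all enol ether geometries are erased when ring B aromatises.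

Key step: step 9

Assumption: the geometry of the silyl enol ether and of the acetal end of the diene is taken as inconsequential because both are lost in the arene, so these compounds are listed as mixtures or with the expected geometry.
Naming note: ArA = 6-(methoxycarbonyl)-2,2,7-trimethyl-4H-1,3-benzodioxin-5-yl (ring A carrying its acetonide).

**Route**

Step 1
Reactants: 1 methyl orsellinate (methyl 2,4-dihydroxy-6-methylbenzoate)
Product: 2 methyl 3-formyl-2,4-dihydroxy-6-methylbenzoate
Conditions: Cl2CHOMe, TiCl4, CH2Cl2, 0 °C; then aq. HCl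
Reagents that add atoms: dichloromethyl methyl ether, COC(Cl)Cl; water, O
Why: Rieche formylation, in which titanium bound to the phenol oxygens should direct the electrophile to C3, the position ortho to both hydroxyls, and the chelated aldehyde resists a second substitution.

Step 2
Reactants: 2 methyl 3-formyl-2,4-dihydroxy-6-methylbenzoate
Product: 3 methyl 2,4-dihydroxy-3-(hydroxymethyl)-6-methylbenzoate
Conditions: NaBH4, THF/MeOH, 0 °C
Reagents that add atoms: none
Why: Borohydride reduction of an aryl aldehyde, which should leave the hindered methyl ester untouched; the sensitive salicyl alcohol is carried on at once.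

Step 3
Reactants: 3 methyl 2,4-dihydroxy-3-(hydroxymethyl)-6-methylbenzoate
Product: 4 methyl 5-hydroxy-2,2,7-trimethyl-4H-1,3-benzodioxine-6-carboxylate (ArA–OH)
Conditions: 2,2-dimethoxypropane, TsOH (cat.), acetone, rt
Reagents that add atoms: 2,2-dimethoxypropane, COC(C)(C)OC
Why: Acid-catalysed acetonide formation on a salicyl alcohol, which under equilibrating conditions should engage the C4 hydroxyl and leave free the C2 hydroxyl that is hydrogen-bonded to the ester.

Step 4
Reactants: 5 methyl 2-oxopentanoate
Product: 6 methyl 3-bromo-2-oxopentanoate (racemic)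
Conditions: Br2, CH2Cl2, 0 °C to rt
Reagents that add atoms: bromine, BrBr
Why: Acid-catalysed α-bromination of a ketone through its enol, C3 being the only enolisable position of the α-keto ester.

Step 5
Reactants: 4 methyl 5-hydroxy-2,2,7-trimethyl-4H-1,3-benzodioxine-6-carboxylate; 6 methyl 3-bromo-2-oxopentanoate
Product: 7 methyl 3-(ArA-oxy)-2-oxopentanoate (racemic)
Conditions: K2CO3, acetone, rt
Reagents that add atoms: none
Why: Williamson-type SN2 displacement of a bromide next to a ketone by a phenoxide, a substitution strongly accelerated by the adjacent carbonyl and therefore expected to tolerate the hindered, chelated phenol.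

Step 6
Reactants: 7 methyl 3-(ArA-oxy)-2-oxopentanoate
Product: 8 methyl 2-(tert-butyldimethylsilyloxy)-3-(ArA-oxy)pent-2-enoate (E/Z mixture)
Conditions: TBSOTf, Et3N, CH2Cl2, 0 °C
Reagents that add atoms: tert-butyldimethylsilyl triflate, CC(C)(C)[Si](C)(C)OS(=O)(=O)C(F)(F)F
Why: Soft enolisation and O-silylation of an α-keto ester to its 2-silyloxy enoate, which can only form toward C3 and removes the racemic centre.

Step 7
Reactants: 8 methyl 2-(tert-butyldimethylsilyloxy)-3-(ArA-oxy)pent-2-enoate
Product: 9 (1E,3Z)-2-(tert-butyldimethylsilyloxy)-1-methoxy-1-(trimethylsilyloxy)-3-(ArA-oxy)penta-1,3-diene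
Conditions: LiN(iPr)2 (LDA), TMSCl present from the start, THF, −78 °C
Reagents that add atoms: chlorotrimethylsilane, C[Si](C)(C)Cl
Why: γ-Deprotonation of a β-oxygenated enoate and O-silylation of the ester dienolate, the way Brassard-type vinylketene acetals are made, with the internal silyl chloride quench meant to trap the dienolate before proton transfer to the ring A benzylic methyl.

Step 8
Reactants: 10 methyl 4-hydroxybut-2-ynoate
Product: 11 methyl 4-(tert-butyldimethylsilyloxy)but-2-ynoate
Conditions: TBSCl, imidazole, CH2Cl2, rt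
Reagents that add atoms: tert-butyldimethylsilyl chloride, CC(C)(C)[Si](C)(C)Cl
Why: Standard silylation of a primary propargylic alcohol.

Step 9
Reactants: 9 (1E,3Z)-2-(tert-butyldimethylsilyloxy)-1-methoxy-1-(trimethylsilyloxy)-3-(ArA-oxy)penta-1,3-diene; 11 methyl 4-(tert-butyldimethylsilyloxy)but-2-ynoate
Product: 15 methyl 5-[(6,7-dihydroxy-4-methyl-1-oxo-1,3-dihydroisobenzofuran-5-yl)oxy]-2,2,7-trimethyl-4H-1,3-benzodioxine-6-carboxylate, via cyclohexa-1,4-diene cycloadduct 12 (not isolated), via trisilylated benzoate 13 (not isolated), via hydroxymethyl benzoate 14 (not isolated)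
Conditions: toluene, 110 °C (sealed tube); then Bu4NF, THF, 0 °C, argon; AcOH quench
Reagents that add atoms: none
Why: The methyl-bearing diene terminus (future B4), which carries the largest HOMO coefficient, bonds to the β-carbon of the ynoate (B3a) and the acetal carbon (B7) to the α-carbon (B7a) in an asynchronous, thermally allowed (4+2) cycloaddition that closes the six-membered carbocycle, and the cyclohexa-1,4-diene then loses methanol across B7 and B4 to give the arene with the silyloxy group kept on B7. Fluoride removes the three silyl groups and the freed benzylic alcohol attacks the neighbouring ester in a 5-exo-trig lactonisation with loss of methanol. The closest known reactions are the cycloadditions of 1-alkoxy-1-silyloxy dienes with alkynoates that give salicylates and the phthalide closure of adducts from 4-oxybut-2-ynoates. No stereocentre survives, since the two sp3 centres of the cycloadduct are destroyed on aromatisation. The step needs regioselectivity, which the two acetal oxygens on B7 and the aryloxy group on B5 should secure by polarising the diene toward B4 against the weaker opposing pull of the B6 silyloxy group, matched with the electrophilic β-carbon of the ynoate; any adduct that has not yet aromatised should collapse to the same B7 phenol when fluoride opens the mixed acetal.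

Step 10
Reactants: 15 methyl 5-[(6,7-dihydroxy-4-methyl-1-oxo-1,3-dihydroisobenzofuran-5-yl)oxy]-2,2,7-trimethyl-4H-1,3-benzodioxine-6-carboxylate
Product: 16 methyl 2-[(6,7-dihydroxy-4-methyl-1-oxo-1,3-dihydroisobenzofuran-5-yl)oxy]-4-hydroxy-3-(hydroxymethyl)-6-methylbenzoate (Compound NP-007516)
Conditions: 1 M aq. HCl, THF, rt
Reagents that add atoms: none
Why: Acid hydrolysis of the isopropylidene acetal of a salicyl alcohol, under which the phthalide, the methyl ester and the diaryl ether should be stable.

**Compound list**
1 | methyl orsellinate (methyl 2,4-dihydroxy-6-methylbenzoate) | COC(=O)c1c(C)cc(O)cc1O | starting material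
2 | methyl 3-formyl-2,4-dihydroxy-6-methylbenzoate | COC(=O)c1c(C)cc(O)c(C=O)c1O | intermediate
3 | methyl 2,4-dihydroxy-3-(hydroxymethyl)-6-methylbenzoate | COC(=O)c1c(C)cc(O)c(CO)c1O | intermediate
4 | methyl 5-hydroxy-2,2,7-trimethyl-4H-1,3-benzodioxine-6-carboxylate (ArA–OH) | COC(=O)c1c(C)cc2OC(C)(C)OCc2c1O | intermediate
5 | methyl 2-oxopentanoate | CCCC(=O)C(=O)OC | starting material
6 | methyl 3-bromo-2-oxopentanoate (racemic) | CCC(Br)C(=O)C(=O)OC | intermediate
7 | methyl 3-(ArA-oxy)-2-oxopentanoate (racemic) | CCC(Oc1c(C(=O)OC)c(C)cc2OC(C)(C)OCc12)C(=O)C(=O)OC | intermediate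
8 | methyl 2-(tert-butyldimethylsilyloxy)-3-(ArA-oxy)pent-2-enoate (E/Z mixture, geometry not defined) | CCC(Oc1c(C(=O)OC)c(C)cc2OC(C)(C)OCc12)=C(O[Si](C)(C)C(C)(C)C)C(=O)OC | intermediate
9 | (1E,3Z)-2-(tert-butyldimethylsilyloxy)-1-methoxy-1-(trimethylsilyloxy)-3-(ArA-oxy)penta-1,3-diene (C4 methyl trans to C2; acetal terminus drawn arbitrarily) | C/C=C(Oc1c(C(=O)OC)c(C)cc2OC(C)(C)OCc12)/C(O[Si](C)(C)C(C)(C)C)=C(/OC)O[Si](C)(C)C | intermediate
10 | methyl 4-hydroxybut-2-ynoate | COC(=O)C#CCO | starting material
11 | methyl 4-(tert-butyldimethylsilyloxy)but-2-ynoate | COC(=O)C#CCO[Si](C)(C)C(C)(C)C | intermediate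
12 | methyl 5-(tert-butyldimethylsilyloxy)-2-[(tert-butyldimethylsilyloxy)methyl]-6-methoxy-3-methyl-4-(ArA-oxy)-6-(trimethylsilyloxy)cyclohexa-1,4-diene-1-carboxylate (mixture of stereoisomers) | COC(=O)C1=C(CO[Si](C)(C)C(C)(C)C)C(C)C(Oc2c(C(=O)OC)c(C)cc3OC(C)(C)OCc23)=C(O[Si](C)(C)C(C)(C)C)C1(OC)O[Si](C)(C)C | intermediate (not isolated)
13 | methyl 3-(tert-butyldimethylsilyloxy)-6-[(tert-butyldimethylsilyloxy)methyl]-5-methyl-4-(ArA-oxy)-2-(trimethylsilyloxy)benzoate | COC(=O)c1c(CO[Si](C)(C)C(C)(C)C)c(C)c(Oc2c(C(=O)OC)c(C)cc3OC(C)(C)OCc23)c(O[Si](C)(C)C(C)(C)C)c1O[Si](C)(C)C | intermediate (not isolated)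
14 | methyl 2,3-dihydroxy-6-(hydroxymethyl)-5-methyl-4-(ArA-oxy)benzoate | COC(=O)c1c(CO)c(C)c(Oc2c(C(=O)OC)c(C)cc3OC(C)(C)OCc23)c(O)c1O | intermediate (not isolated)
15 | methyl 5-[(6,7-dihydroxy-4-methyl-1-oxo-1,3-dihydroisobenzofuran-5-yl)oxy]-2,2,7-trimethyl-4H-1,3-benzodioxine-6-carboxylate | COC(=O)c1c(C)cc2OC(C)(C)OCc2c1Oc1c(C)c2COC(=O)c2c(O)c1O | intermediate
16 | methyl 2-[(6,7-dihydroxy-4-methyl-1-oxo-1,3-dihydroisobenzofuran-5-yl)oxy]-4-hydroxy-3-(hydroxymethyl)-6-methylbenzoate (Compound NP-007516) | COC(=O)c1c(C)cc(O)c(CO)c1Oc1c(C)c2c(c(O)c1O)C(=O)OC2 | target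

**Count**
Total steps: 10. Longest linear sequence: 8 steps (steps 1, 2, 3, 5, 6, 7, 9, 10 from methyl orsellinate); steps 4 and 8 are one-step side branches.

**Steps most likely to fail**

Step 9. The crowded, fully substituted diene may add too slowly to the singly activated alkyne, so that thermal breakdown or hydrolysis of the ketene acetal overtakes the cycloaddition. The fallback sets out from 9 and changes both the dienophile and the way the lactone closes. The smaller and more electron-poor methyl 4,4-diethoxybut-2-ynoate F1 is made from 3,3-diethoxyprop-1-yne, n-BuLi and methyl chloroformate. Heating it with 9, followed by Bu4NF, should give methyl 6-(diethoxymethyl)-2,3-dihydroxy-5-methyl-4-(ArA-oxy)benzoate F2. Dilute aqueous acid then unmasks the aldehyde and removes the acetonide to give methyl 6-formyl-2,3-dihydroxy-4-[3-hydroxy-2-(hydroxymethyl)-6-(methoxycarbonyl)-5-methylphenoxy]-5-methylbenzoate F3. NaBH4 reduction of the aldehyde, with lactonisation of the resulting benzylic alcohol onto the neighbouring ester, comes back to the route at 16.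

Step 7. The amide base may remove a proton from the ring A benzylic methyl (lateral metalation of the ortho-toluate) in competition with the γ-position, and the new trisubstituted alkene may form without geometric control. The fallback sets out from 8 and installs the alkene before the silylation. Saegusa–Ito dehydrogenation (Pd(OAc)2, MeCN) should give the enone methyl (Z)-3-(ArA-oxy)-2-oxopent-3-enoate F4, with the methyl group trans to the carbonyl. Luche reduction (NaBH4, CeCl3, MeOH, −78 °C) gives the allylic alcohol methyl (Z)-3-(ArA-oxy)-2-hydroxypent-3-enoate F5. Silylation (TBSOTf, 2,6-lutidine) gives methyl (Z)-2-(tert-butyldimethylsilyloxy)-3-(ArA-oxy)pent-3-enoate F6. Its doubly activated α-proton is removed by the weaker base LiN(SiMe3)2 in the presence of TMSCl, which comes back to the route at 9.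

Step 5. The carbonate base may eliminate HBr from the bromo keto ester, or the phenoxide may add to the keto carbonyl, faster than the hindered phenoxide displaces the secondary bromide. The fallback sets out from 4 and makes the C–O bond by epoxide opening. Racemic methyl trans-3-ethyloxirane-2-carboxylate F7 is made by Darzens condensation of propanal with methyl chloroacetate (NaOMe). The phenoxide of 4 (Cs2CO3, DMF, 60 °C) should open it at C3 to give methyl 3-(ArA-oxy)-2-hydroxypentanoate F8. Dess–Martin oxidation of the secondary alcohol comes back to the route at 7.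

**Further compounds**
F1 | step 9 | methyl 4,4-diethoxybut-2-ynoate | CCOC(OCC)C#CC(=O)OC
F2 | step 9 | methyl 6-(diethoxymethyl)-2,3-dihydroxy-5-methyl-4-(ArA-oxy)benzoate | COC(=O)c1c(C(OCC)OCC)c(C)c(Oc2c(C(=O)OC)c(C)cc3OC(C)(C)OCc23)c(O)c1O
F3 | step 9 | methyl 6-formyl-2,3-dihydroxy-4-[3-hydroxy-2-(hydroxymethyl)-6-(methoxycarbonyl)-5-methylphenoxy]-5-methylbenzoate | COC(=O)c1c(C=O)c(C)c(Oc2c(C(=O)OC)c(C)cc(O)c2CO)c(O)c1O
F4 | step 7 | methyl (Z)-3-(ArA-oxy)-2-oxopent-3-enoate | C/C=C(Oc1c(C(=O)OC)c(C)cc2OC(C)(C)OCc12)/C(=O)C(=O)OC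
F5 | step 7 | methyl (Z)-3-(ArA-oxy)-2-hydroxypent-3-enoate (racemic) | C/C=C(Oc1c(C(=O)OC)c(C)cc2OC(C)(C)OCc12)/C(O)C(=O)OC
F6 | step 7 | methyl (Z)-2-(tert-butyldimethylsilyloxy)-3-(ArA-oxy)pent-3-enoate (racemic) | C/C=C(Oc1c(C(=O)OC)c(C)cc2OC(C)(C)OCc12)/C(O[Si](C)(C)C(C)(C)C)C(=O)OC
F7 | step 5 | methyl trans-3-ethyloxirane-2-carboxylate (racemic, one enantiomer drawn) | CC[C@H]1O[C@@H]1C(=O)OC
F8 | step 5 | methyl 3-(ArA-oxy)-2-hydroxypentanoate (racemic, relative configuration drawn) | CC[C@H](Oc1c(C(=O)OC)c(C)cc2OC(C)(C)OCc12)[C@H](O)C(=O)OC
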